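**Retrosynthetic overview**
1. C=C bond: the target comes from a Horner–Wadsworth–Emmons olefination between O-silylated syringaldehyde and the α-phosphoryl enolate of the β-(3,4,5-trimethoxybenzyl)butyrolactone.
2. Aryl–CH2 bond: that enolate comes from copper-catalysed homoconjugate addition of 3,4,5-trimethoxyphenylmagnesium bromide to the cyclopropane CH2 of a 1-phosphoryl-3-oxabicyclo[3.1.0]hexan-2-one. The enolate is never quenched, so both C–C bonds are made in one flask.
3. The bicycle comes from (S)-epichlorohydrin and triethyl phosphonoacetate. Double alkylation plus lactonisation closes the cyclopropane and the γ-lactone in a single operation, and the only stereocentre comes from the chiral pool.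
4. Ring order: both arenes are bought. The cyclopropane forms first and the lactone follows in the same flask (step 1). The cyclopropane is consumed as a strained electrophile in step 3, and the lactone is kept.

Assumption: the SMILES is read as the (3E,4S) isomer, with the aryl group trans to the lactone C=O. The descriptors (1S,5R) in 6 and (4R) in 11 differ from (4S) only because P outranks O in the priority rules. The spatial arrangement never changes.

**Step 1**
Reactants: 1 (S)-epichlorohydrin; 2 triethyl phosphonoacetate
Product: 6 diethyl [(1S,5R)-2-oxo-3-oxabicyclo[3.1.0]hexan-1-yl]phosphonate, via chlorohydrin alkoxide 3 (not isolated), via epoxide 4 (not isolated), via cyclopropylmethanol 5 (not isolated)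
Conditions: 2 (1.15 equiv), NaOEt (1.1 equiv), EtOH, 0 °C; add 1 (1.0 equiv); 0 °C to reflux, 16 h
Reagents that add atoms: none
Why: Proposed new method: the phosphonoacetate carbanion opens the epoxide of 1 at its CH2 terminus, alkoxide 3 expels chloride to give epoxide 4 with the C–O stereocentre untouched, the re-formed carbanion closes the cyclopropane by 3-exo-tet SN2 attack with clean inversion at that carbon (the CH2O arm settles trans to the bulkier phosphoryl group and cis to the ester), and 5 lactonises at once, so cyclopropane and lactone arise in one flask with chiral-pool stereocontrol; the closest known reaction type is the double alkylation–lactonisation of diethyl malonate or sulfonylacetonitriles with epichlorohydrin under NaOEt/EtOH.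

**Step 2**
Reactants: 7 syringaldehyde
Product: 8 4-[(tert-butyldimethylsilyl)oxy]-3,5-dimethoxybenzaldehyde
Conditions: TBSCl (1.2 equiv), imidazole (2.5 equiv), DMF, 23 °C, 12 h
Reagents that add atoms: tert-butyldimethylsilyl chloride (TBSCl), CC(C)(C)[Si](C)(C)Cl
Why: Imidazole-promoted silyl ether formation masks the acidic phenol, which would otherwise protonate enolate 11 and deactivate the aldehyde as its phenoxide; no stereocentre is involved.

**Step 3**
Reactants: 9 5-bromo-1,2,3-trimethoxybenzene; 6 diethyl [(1S,5R)-2-oxo-3-oxabicyclo[3.1.0]hexan-1-yl]phosphonate; 8 4-[(tert-butyldimethylsilyl)oxy]-3,5-dimethoxybenzaldehyde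
Product: 13 (3E,4S)-3-(4-hydroxy-3,5-dimethoxybenzylidene)-4-(3,4,5-trimethoxybenzyl)dihydrofuran-2(3H)-one, via aryl Grignard 10 (not isolated), via magnesium phosphonoenolate 11 (not isolated), via silyl ether 12 (not isolated)
Conditions: 9 (1.15 equiv), Mg turnings (1.2 equiv), THF, 45 °C; cool to −30 °C, CuBr·SMe2 (20 mol %), then 6 (1.0 equiv), −30 → 0 °C, 2 h; 8 (1.3 equiv), 0 → 65 °C, 8 h; then MeOH, KHF2 (4 equiv), 23 °C, 2 h; one flask
Reagents that add atoms: none
Why: Proposed new method: the copper-catalysed homoconjugate addition of 10 strikes the unhindered cyclopropane CH2 of doubly activated 6 in SN2 fashion, breaks the C1–C6 bond without touching the stereocentre and releases chelated magnesium enolate 11, which is the nucleophile of a magnesium-mediated Horner–Wadsworth–Emmons olefination, so that 8 gives the thermodynamic E-arylidene lactone 12 by reversible addition and irreversible phosphate loss, and mildly acidic KHF2 then frees the phenol without deprotonating the allylic stereocentre; the closest known reaction types are the Grignard/copper opening of the analogous 1-ethoxycarbonyl bicyclic lactone and olefinations of Grignard-generated magnesium phosphonoenolates.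

**Compound list**
1 | (S)-epichlorohydrin, (2S)-2-(chloromethyl)oxirane | ClC[C@@H]1CO1 | starting material
2 | triethyl phosphonoacetate | CCOC(=O)CP(=O)(OCC)OCC | starting material
3 | ethyl (4S)-5-chloro-2-(diethoxyphosphoryl)-4-hydroxypentanoate (present as sodium alkoxide, C2 epimers) | CCOC(=O)C(C[C@H](O)CCl)P(=O)(OCC)OCC | intermediate
4 | ethyl 2-(diethoxyphosphoryl)-3-[(2S)-oxiran-2-yl]propanoate (C2 epimers) | CCOC(=O)C(C[C@H]1CO1)P(=O)(OCC)OCC | intermediate
5 | ethyl (1S,2R)-1-(diethoxyphosphoryl)-2-(hydroxymethyl)cyclopropane-1-carboxylate (CH2OH cis to the ester) | CCOC(=O)[C@]1(P(=O)(OCC)OCC)C[C@@H]1CO | intermediate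
6 | diethyl [(1S,5R)-2-oxo-3-oxabicyclo[3.1.0]hexan-1-yl]phosphonate (cis-fused cyclopropane/γ-lactone, phosphoryl on the ring-fusion carbon next to C=O) | O=C1OC[C@H]2C[C@@]12P(=O)(OCC)OCC | intermediate
7 | syringaldehyde, 4-hydroxy-3,5-dimethoxybenzaldehyde | COc1cc(C=O)cc(OC)c1O | starting material
8 | 4-[(tert-butyldimethylsilyl)oxy]-3,5-dimethoxybenzaldehyde | COc1cc(C=O)cc(OC)c1O[Si](C)(C)C(C)(C)C | intermediate
9 | 5-bromo-1,2,3-trimethoxybenzene | COc1cc(Br)cc(OC)c1OC | starting material
10 | (3,4,5-trimethoxyphenyl)magnesium bromide | COc1cc([Mg]Br)cc(OC)c1OC | intermediate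
11 | bromomagnesium enolate of diethyl [(4R)-2-oxo-4-(3,4,5-trimethoxybenzyl)tetrahydrofuran-3-yl]phosphonate | CCOP(=O)(OCC)C1=C(O[Mg]Br)OC[C@H]1Cc1cc(OC)c(OC)c(OC)c1 | intermediate
12 | (3E,4S)-3-{4-[(tert-butyldimethylsilyl)oxy]-3,5-dimethoxybenzylidene}-4-(3,4,5-trimethoxybenzyl)dihydrofuran-2(3H)-one | COc1cc(/C=C2/C(=O)OC[C@H]2Cc2cc(OC)c(OC)c(OC)c2)cc(OC)c1O[Si](C)(C)C(C)(C)C | intermediate
13 | (3E,4S)-3-(4-hydroxy-3,5-dimethoxybenzylidene)-4-(3,4,5-trimethoxybenzyl)dihydrofuran-2(3H)-one | COc1cc(/C=C2/C(=O)OC[C@H]2Cc2cc(OC)c(OC)c(OC)c2)cc(OC)c1O | target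

**Total step count:** 3. **Longest linear sequence:** 2 (step 1 then step 3, or step 2 then step 3).

**Steps most likely to fail, with fallbacks**

Step 3 is the most exposed.
- An aryl copper reagent may be too sluggish for a cyclopropane activated by a phosphonate instead of a second ester.
- The Grignard reagent may attack the lactone carbonyl.
- The hindered magnesium enolate may add to 8 without eliminating.

The fallback sets out from 1 and comes back to the route at 12. It replaces the phosphonate logic with ester and aldol logic.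
- Compound 1 is condensed with diethyl malonate (NaOEt, EtOH, reflux) to ethyl (1R,5S)-2-oxo-3-oxabicyclo[3.1.0]hexane-1-carboxylate F1.
- Grignard 10 with catalytic CuBr·SMe2 (THF, −30 °C) opens it to ethyl (4S)-2-oxo-4-(3,4,5-trimethoxybenzyl)tetrahydrofuran-3-carboxylate F2.
- Krapcho dealkoxycarbonylation (LiCl, wet DMSO, 140 °C) gives (4S)-4-(3,4,5-trimethoxybenzyl)dihydrofuran-2(3H)-one F3.
- Its lithium enolate (LiN(SiMe3)2, THF, −78 °C) adds to 8 to give the aldol (4S)-3-{[4-(tert-butyldimethylsilyloxy)-3,5-dimethoxyphenyl](hydroxy)methyl}-4-(3,4,5-trimethoxybenzyl)dihydrofuran-2(3H)-one F4.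
- Acetylation (Ac2O, Et3N, DMAP, CH2Cl2) gives the corresponding benzylic acetate F5.
- E1cB elimination with DBU in toluene delivers 12, which is desilylated with KHF2 as in the last stage of step 3.

Step 1 is second.
- The cyclopropane closure may place the hydroxymethyl arm cis to phosphorus, which gives a cyclic phosphonate instead of the lactone.
- Direct SN2 displacement at the C–Cl bond leads to the enantiomer and erodes ee.
- Phosphoryl transfer to the alkoxide may compete.

The fallback sets out from 2 and comes back at 6, with carbene chemistry in place of alkylation chemistry.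
- DMAP-catalysed transesterification of 2 with allyl alcohol (toluene, reflux, ethanol distilled off) gives allyl 2-(diethoxyphosphoryl)acetate F6.
- Diazo transfer (4-acetamidobenzenesulfonyl azide, DBU, MeCN, 0 °C) gives allyl 2-diazo-2-(diethoxyphosphoryl)acetate F7.
- Enantioselective intramolecular cyclopropanation with the chiral dirhodium carboxylate Rh2(S-TCPTTL)4, or its enantiomer (whichever delivers the (1S,5R) series on screening), in CH2Cl2 gives 6.
- Cyclopropane and lactone again close in one event. The cis fusion is geometrically enforced, so the diastereomer problem disappears.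

Step 2 is third. The silylation itself is routine. The risk is that the aryl silyl ether, which sits para to the aldehyde, is stripped by magnesium alkoxides or phosphate at 65 °C before the olefination.

The fallback sets out from 7 and comes back at 13. It drops the protecting group altogether.
- Compound 7 is deprotonated with LiN(SiMe3)2 (1.0 equiv, THF, 0 °C) to lithium 4-formyl-2,6-dimethoxyphenolate F8.
- This solution is added to enolate 11 in place of 8 and held at reflux. Addition to the deactivated aldehyde is slow, but the irreversible phosphate loss drives the reaction.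
- Work-up with dilute HCl gives 13 directly, and no fluoride stage is needed.

**Further compounds**
F1 | step 3 | ethyl (1R,5S)-2-oxo-3-oxabicyclo[3.1.0]hexane-1-carboxylate | O=C1OC[C@H]2C[C@@]12C(=O)OCC
F2 | step 3 | ethyl (4S)-2-oxo-4-(3,4,5-trimethoxybenzyl)tetrahydrofuran-3-carboxylate (C3 epimers) | CCOC(=O)C1C(=O)OC[C@H]1Cc1cc(OC)c(OC)c(OC)c1
F3 | step 3 | (4S)-4-(3,4,5-trimethoxybenzyl)dihydrofuran-2(3H)-one | O=C1OC[C@@H](Cc2cc(OC)c(OC)c(OC)c2)C1
F4 | step 3 | (4S)-3-{[4-(tert-butyldimethylsilyloxy)-3,5-dimethoxyphenyl](hydroxy)methyl}-4-(3,4,5-trimethoxybenzyl)dihydrofuran-2(3H)-one (carbinol epimers) | COc1cc(C(O)C2C(=O)OC[C@H]2Cc2cc(OC)c(OC)c(OC)c2)cc(OC)c1O[Si](C)(C)C(C)(C)C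
F5 | step 3 | benzylic acetate of F4 | COc1cc(C(OC(C)=O)C2C(=O)OC[C@H]2Cc2cc(OC)c(OC)c(OC)c2)cc(OC)c1O[Si](C)(C)C(C)(C)C
F6 | step 1 | allyl 2-(diethoxyphosphoryl)acetate | C=CCOC(=O)CP(=O)(OCC)OCC
F7 | step 1 | allyl 2-diazo-2-(diethoxyphosphoryl)acetate | C=CCOC(=O)C(=[N+]=[N-])P(=O)(OCC)OCC
F8 | step 2 | lithium 4-formyl-2,6-dimethoxyphenolate | [Li+].[O-]c1c(OC)cc(C=O)cc1OC
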